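**Retrosynthetic overview**
- Target ⇐ acid-mediated shift of the C1 hydrogen to C8 in a 1H-isochromene ortho-quinol ⇐ reagent-controlled hydroxylation at C7 that dearomatises a 6-hydroxy-1H-isochromene (last step; both ring stereocentres set there).
- Pyran ring ⇐ the C3 ketone (enol) oxygen closes onto an electrophilic C1 (p-quinone-methide-type benzylic cation) of an open-chain 2-oxoalkyl arene.
- Open-chain arene ⇐ Pd α-arylation (C4–C4a bond) of an aryl bromide with the bis-silyl dienolate of (E)-4-oxopent-2-enoic acid; C1 ⇐ directed magnesiation between ester and bromine, then methoxymethylation.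
- Ester ⇐ Mitsunobu inversion of (2R,4S)-4-methylhexan-2-ol (from (S)-1-bromo-2-methylbutane by Weinreb ketone synthesis and enzymatic reduction) with 5-bromo-3-hydroxy-2-methylbenzoic acid.
- Ring order: benzene ring bought → pyran ring closed (step 8) → carbocycle dearomatised and C7/C8 set (step 9).

Assumption: the metabolite is taken to arise as the azaphilones do (benzenoid polyketide, pyran closure by the C3 oxygen at C1, flavin-monooxygenase hydroxylation at C7), and acid 6 is taken as a catalogue compound (otherwise one LiOH hydrolysis of its methyl ester).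

**Step 1**
Reactants: 1 (S)-1-bromo-2-methylbutane; 2 N-methoxy-N-methylacetamide
Product: 4 (S)-4-methylhexan-2-one, via Grignard reagent 3 (not isolated)
Conditions: Mg, THF, reflux; then 2, 0 °C → rt; aq. HCl
Reagents that add atoms: none
Why: Weinreb ketone synthesis; the chelated tetrahedral adduct stops at the ketone and the existing stereocentre (β to magnesium) is not touched.

**Step 2**
Reactants: 4 (S)-4-methylhexan-2-one
Product: 5 (2R,4S)-4-methylhexan-2-ol
Conditions: Lactobacillus kefir alcohol dehydrogenase, NADP+ (cat.), i-PrOH, MgCl2 (1 mM), phosphate buffer pH 7, 30 °C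
Reagents that add atoms: none
Why: Biocatalytic anti-Prelog ketone reduction; the enzyme delivers hydride to one face of methyl ketones to give (R)-2-alkanols in high ee, so C2 is set by the catalyst and not by the remote (4S) centre.

**Step 3**
Reactants: 5 (2R,4S)-4-methylhexan-2-ol; 6 5-bromo-3-hydroxy-2-methylbenzoic acid
Product: 7 (2S,4S)-4-methylhexan-2-yl 5-bromo-3-hydroxy-2-methylbenzoate
Conditions: PPh3, DIAD, THF, 0 °C → rt (6 in slight excess)
Reagents that add atoms: none
Why: Mitsunobu esterification; the carboxylic acid, far more acidic than the phenol, is the pronucleophile and displaces the activated alcohol by SN2 with inversion, turning (2R) into the (2S) ester of the target.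

**Step 4**
Reactants: 7 (2S,4S)-4-methylhexan-2-yl 5-bromo-3-hydroxy-2-methylbenzoate
Product: 8 (2S,4S)-4-methylhexan-2-yl 5-bromo-2-methyl-3-(triethylsilyloxy)benzoate
Conditions: TESCl, imidazole, DMF, 0 °C → rt
Reagents that add atoms: chlorotriethylsilane, CC[Si](Cl)(CC)CC
Why: Standard phenol silylation; the bulky, weakly coordinating silyl ether removes the acidic proton and does not direct metalation to the neighbouring C–H.

**Step 5**
Reactants: 8 (2S,4S)-4-methylhexan-2-yl 5-bromo-2-methyl-3-(triethylsilyloxy)benzoate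
Product: 10 (2S,4S)-4-methylhexan-2-yl 3-bromo-2-(methoxymethyl)-6-methyl-5-(triethylsilyloxy)benzoate, via arylmagnesium chloride 9 (not isolated)
Conditions: TMPMgCl·LiCl (1.3 equiv), THF, −20 °C, 3 h; then MeOCH2Cl, −20 °C → rt
Reagents that add atoms: chloromethyl methyl ether, COCCl
Why: Knochel–Hauser base directed ortho-magnesiation removes the one ring hydrogen flanked by the coordinating ester and the acidifying bromine (both tolerated at −20 °C), and the aryl Grignard is alkylated by the α-chloro ether, so C1 enters at the alcohol oxidation level without a free alkoxide that would lactonise onto the ester.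

**Step 6**
Reactants: 11 (E)-4-oxopent-2-enoic acid
Product: 12 trimethylsilyl (E)-4-(trimethylsilyloxy)penta-2,4-dienoate
Conditions: TMSOTf (2.2 equiv), Et3N (2.5 equiv), Et2O, 0 °C
Reagents that add atoms: trimethylsilyl trifluoromethanesulfonate, C[Si](C)(C)OS(=O)(=O)C(F)(F)F
Why: Soft enolisation; the methyl ketone can enolise only towards CH3, giving the 2-silyloxydiene, and the acid is masked as its silyl ester.

**Step 7**
Reactants: 10 (2S,4S)-4-methylhexan-2-yl 3-bromo-2-(methoxymethyl)-6-methyl-5-(triethylsilyloxy)benzoate; 12 trimethylsilyl (E)-4-(trimethylsilyloxy)penta-2,4-dienoate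
Product: 13 (2S,4S)-4-methylhexan-2-yl 3-[(3E)-4-carboxy-2-oxobut-3-en-1-yl]-2-(methoxymethyl)-6-methyl-5-(triethylsilyloxy)benzoate
Conditions: Pd(dba)2 (5 mol %), P(t-Bu)3 (10 mol %), ZnF2 (0.6 equiv), 12 (1.5 equiv), DMF, 70 °C; aq. NaH2PO4 work-up
Reagents that add atoms: none
Why: Kuwajima–Hartwig-type palladium-catalysed α-arylation of a silyl enol ether; ZnF2 releases a mild zinc enolate that transmetalates to the arylpalladium bromide formed by oxidative addition to zerovalent palladium, and the work-up hydrolyses the silyl ester to the free acid.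

**Step 8**
Reactants: 13 (2S,4S)-4-methylhexan-2-yl 3-[(3E)-4-carboxy-2-oxobut-3-en-1-yl]-2-(methoxymethyl)-6-methyl-5-(triethylsilyloxy)benzoate
Product: 14 (2S,4S)-4-methylhexan-2-yl 3-[(E)-2-carboxyethenyl]-6-hydroxy-7-methyl-1H-isochromene-8-carboxylate
Conditions: TFA (10 equiv), CH2Cl2 (0.01 M), 0 °C → rt, under Ar
Reagents that add atoms: none
Why: Acid-mediated oxa-cyclisation of the cyclodehydration type: TFA removes the silyl group and ionises the para-oxygenated benzylic methyl ether to a protonated p-quinone methide, the C3 ketone oxygen captures C1 through a six-membered transition state, and loss of the C4 proton gives the enol ether of the 1H-isochromene.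

**Step 9**
Reactants: 14 (2S,4S)-4-methylhexan-2-yl 3-[(E)-2-carboxyethenyl]-6-hydroxy-7-methyl-1H-isochromene-8-carboxylate
Product: 16 (2S,4S)-4-methylhexan-2-yl (7R,8R)-3-[(E)-2-carboxyethenyl]-7-hydroxy-7-methyl-6-oxo-7,8-dihydro-6H-isochromene-8-carboxylate, via ortho-quinol 15 (not isolated)
Conditions: (R)-2,2'-diiodyl-1,1'-binaphthyl (0.55 equiv), THF, −20 °C → rt; then TFA (1 equiv), CH2Cl2, rt
Reagents that add atoms: (R)-2,2'-diiodyl-1,1'-binaphthyl, O=I(=O)c1ccc2ccccc2c1-c1c(I(=O)=O)ccc2ccccc12
Why: Proposed new method: the phenol exchanges onto the chiral iodyl (pentavalent iodine) centre and oxygen is passed intramolecularly to the methyl-bearing ortho carbon C7 (closest known reaction type: hydroxylative phenol dearomatisation of 2-alkylphenols by IBX-type and chiral biaryl iodyl reagents), giving ortho-quinol 15 with C7 set by the reagent, after which acid moves the C1 hydrogen to C8 through a pyrylium enol and reversible protonation leaves C8 in the configuration expected to be more stable (ester trans to the C7 methyl, cis to the hydroxyl), i.e. (7R,8R).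

**Compound list**
1 | (S)-1-bromo-2-methylbutane | CC[C@H](C)CBr | starting material
2 | N-methoxy-N-methylacetamide | CC(=O)N(C)OC | starting material
3 | (S)-2-methylbutylmagnesium bromide | CC[C@H](C)C[Mg]Br | intermediate
4 | (S)-4-methylhexan-2-one | CC[C@H](C)CC(C)=O | intermediate
5 | (2R,4S)-4-methylhexan-2-ol | CC[C@H](C)C[C@@H](C)O | intermediate
6 | 5-bromo-3-hydroxy-2-methylbenzoic acid | Cc1c(O)cc(Br)cc1C(=O)O | starting material
7 | (2S,4S)-4-methylhexan-2-yl 5-bromo-3-hydroxy-2-methylbenzoate | CC[C@H](C)C[C@H](C)OC(=O)c1cc(Br)cc(O)c1C | intermediate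
8 | (2S,4S)-4-methylhexan-2-yl 5-bromo-2-methyl-3-(triethylsilyloxy)benzoate | CC[C@H](C)C[C@H](C)OC(=O)c1cc(Br)cc(O[Si](CC)(CC)CC)c1C | intermediate
9 | arylmagnesium chloride of 8 (Mg on the ring carbon between ester and bromine) | CC[C@H](C)C[C@H](C)OC(=O)c1c([Mg]Cl)c(Br)cc(O[Si](CC)(CC)CC)c1C | intermediate
10 | (2S,4S)-4-methylhexan-2-yl 3-bromo-2-(methoxymethyl)-6-methyl-5-(triethylsilyloxy)benzoate | CC[C@H](C)C[C@H](C)OC(=O)c1c(COC)c(Br)cc(O[Si](CC)(CC)CC)c1C | intermediate
11 | (E)-4-oxopent-2-enoic acid | CC(=O)/C=C/C(=O)O | starting material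
12 | trimethylsilyl (E)-4-(trimethylsilyloxy)penta-2,4-dienoate | C=C(O[Si](C)(C)C)/C=C/C(=O)O[Si](C)(C)C | intermediate
13 | (2S,4S)-4-methylhexan-2-yl 3-[(3E)-4-carboxy-2-oxobut-3-en-1-yl]-2-(methoxymethyl)-6-methyl-5-(triethylsilyloxy)benzoate | CC[C@H](C)C[C@H](C)OC(=O)c1c(COC)c(CC(=O)/C=C/C(=O)O)cc(O[Si](CC)(CC)CC)c1C | intermediate
14 | (2S,4S)-4-methylhexan-2-yl 3-[(E)-2-carboxyethenyl]-6-hydroxy-7-methyl-1H-isochromene-8-carboxylate | CC[C@H](C)C[C@H](C)OC(=O)c1c(C)c(O)cc2C=C(/C=C/C(=O)O)OCc12 | intermediate
15 | (2S,4S)-4-methylhexan-2-yl (7R)-3-[(E)-2-carboxyethenyl]-7-hydroxy-7-methyl-6-oxo-6,7-dihydro-1H-isochromene-8-carboxylate | CC[C@H](C)C[C@H](C)OC(=O)C1=C2COC(/C=C/C(=O)O)=CC2=CC(=O)[C@]1(C)O | intermediate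
16 | (2S,4S)-4-methylhexan-2-yl (7R,8R)-3-[(E)-2-carboxyethenyl]-7-hydroxy-7-methyl-6-oxo-7,8-dihydro-6H-isochromene-8-carboxylate (CNP0114760.1) | CC[C@H](C)C[C@H](C)OC(=O)[C@@H]1C2=COC(/C=C/C(=O)O)=CC2=CC(=O)[C@]1(C)O | target

**Step count**
Total: 9 steps. Longest linear sequence: 8 steps (1, 2, 3, 4, 5, 7, 8, 9).

**Three steps most likely to fail**

Step 9 (highest risk). The iodyl reagent may oxygenate the free ortho position C5, dehydrogenate 14 at C1 to the quinone methide, or give weak facial control; the sense of induction of the (R)-reagent is inferred, not proven, for this phenol, and the C8 preference rests on conformational reasoning. The fallback sets out from 14. Benzeneseleninic anhydride, (PhSeO)2O, in THF at rt performs a Barton ortho-hydroxylation through a [2,3]-shift of the aryl seleninate. It gives 15 together with its C7 epimer, (2S,4S)-4-methylhexan-2-yl (7S)-3-[(E)-2-carboxyethenyl]-7-hydroxy-7-methyl-6-oxo-6,7-dihydro-1H-isochromene-8-carboxylate F4. TFA then converts the pair into 16 and (2S,4S)-4-methylhexan-2-yl (7S,8S)-3-[(E)-2-carboxyethenyl]-7-hydroxy-7-methyl-6-oxo-7,8-dihydro-6H-isochromene-8-carboxylate F5. These two are diastereomers because of the (2S,4S)-ester and are separated by preparative HPLC, so the route is rejoined at 16.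

Step 7. The arylpalladium species may instead undergo Heck insertion into the enoate, the zinc enolate may add to the product enone, or a second arylation may occur. The fallback sets out from 10 and brings the side chain in as an alkyne. Sonogashira coupling (PdCl2(PPh3)2, CuI, Et3N) with (E)-pent-2-en-4-ynoic acid gives (2S,4S)-4-methylhexan-2-yl 3-[(3E)-4-carboxybut-3-en-1-yn-1-yl]-2-(methoxymethyl)-6-methyl-5-(triethylsilyloxy)benzoate F1. AuCl3 (5 mol %) with TFA in CH2Cl2 then triggers 6-endo attack of the benzylic ether oxygen on the alkyne, loss of the O-methyl group and removal of the silyl group. This gives 14 directly, so the route is rejoined at 14 and step 8 is also replaced.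

Step 8. In acid the benzylic cation can be captured by the neighbouring ester (phthalide formation with loss of the chiral alcohol), and the 1H-isochromene can disproportionate by hydride transfer. The fallback sets out from 13 and closes the pyran under base through the neutral p-quinone methide. BCl3 (CH2Cl2, −78 °C) converts the benzylic methyl ether into the chloride, (2S,4S)-4-methylhexan-2-yl 3-[(3E)-4-carboxy-2-oxobut-3-en-1-yl]-2-(chloromethyl)-6-methyl-5-(triethylsilyloxy)benzoate F2. CsF and i-Pr2NEt in MeCN at rt then remove the silyl group, and the phenolate expels chloride to give (2S,4S)-4-methylhexan-2-yl 5-[(3E)-4-carboxy-2-oxobut-3-en-1-yl]-2-methyl-6-methylidene-3-oxocyclohexa-1,4-diene-1-carboxylate F3. The side-chain enol oxygen adds to its methylene carbon to give 14, where the route is rejoined.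

**Further compounds**
F1 | step 7 | (2S,4S)-4-methylhexan-2-yl 3-[(3E)-4-carboxybut-3-en-1-yn-1-yl]-2-(methoxymethyl)-6-methyl-5-(triethylsilyloxy)benzoate | CC[C@H](C)C[C@H](C)OC(=O)c1c(COC)c(C#C/C=C/C(=O)O)cc(O[Si](CC)(CC)CC)c1C
F2 | step 8 | (2S,4S)-4-methylhexan-2-yl 3-[(3E)-4-carboxy-2-oxobut-3-en-1-yl]-2-(chloromethyl)-6-methyl-5-(triethylsilyloxy)benzoate | CC[C@H](C)C[C@H](C)OC(=O)c1c(CCl)c(CC(=O)/C=C/C(=O)O)cc(O[Si](CC)(CC)CC)c1C
F3 | step 8 | (2S,4S)-4-methylhexan-2-yl 5-[(3E)-4-carboxy-2-oxobut-3-en-1-yl]-2-methyl-6-methylidene-3-oxocyclohexa-1,4-diene-1-carboxylate | CC[C@H](C)C[C@H](C)OC(=O)C1=C(C)C(=O)C=C(CC(=O)/C=C/C(=O)O)C1=C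
F4 | step 9 | (2S,4S)-4-methylhexan-2-yl (7S)-3-[(E)-2-carboxyethenyl]-7-hydroxy-7-methyl-6-oxo-6,7-dihydro-1H-isochromene-8-carboxylate | CC[C@H](C)C[C@H](C)OC(=O)C1=C2COC(/C=C/C(=O)O)=CC2=CC(=O)[C@@]1(C)O
F5 | step 9 | (2S,4S)-4-methylhexan-2-yl (7S,8S)-3-[(E)-2-carboxyethenyl]-7-hydroxy-7-methyl-6-oxo-7,8-dihydro-6H-isochromene-8-carboxylate | CC[C@H](C)C[C@H](C)OC(=O)[C@H]1C2=COC(/C=C/C(=O)O)=CC2=CC(=O)[C@@]1(C)O
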